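**Strategy.** Ring C of the flavone is cut at C8a–O1, C4a–C4 and O1–C2, which leaves a ring A aryne (C4a≡C8a) and a ring B arylpropiolic acid. In one operation fluoride frees the aryne, the carboxylate adds, the acyl group moves to carbon and the resulting phenoxide closes the pyranone. The step exploits the oxygen on C5 of ring A: sitting next to C4a, it polarises the aryne so that oxygen enters at C8a and the carbonyl carbon at C4a. The precursors are an ortho-silylaryl triflate with OMOM beside the silylated carbon and a prenyl ether kept for the later Claisen shift to C8, and a chromenyl propiolic acid.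

Key step: step 12

Assumption: the target is achiral, so no stereocentre has to be set; "prenyl" means 3-methylbut-2-en-1-yl; prenol, 2-bromo-4,5-dimethoxybenzaldehyde, 3-chloro-3-methylbut-1-yne and the prenylstannane are taken as bought.

**Ring A fragment**

Step 1
Reactants: 1 phloroglucinol; 2 3-methylbut-2-en-1-ol (prenol)
Product: 3 5-[(3-methylbut-2-en-1-yl)oxy]benzene-1,3-diol
Conditions: 1 (3 equiv), 2 (1 equiv), PPh3, DIAD, THF, 0 °C → rt; excess 1 washed out with water
Reagents that add atoms: none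
Why: Mitsunobu etherification alkylates a phenol oxygen under neutral conditions, and the excess of water-soluble triol should hold the reaction at the monoether and avoid the C-alkylation that phloroglucinol shows with prenyl halides and base.

Step 2
Reactants: 3 5-[(3-methylbut-2-en-1-yl)oxy]benzene-1,3-diol
Product: 4 2-iodo-5-[(3-methylbut-2-en-1-yl)oxy]benzene-1,3-diol
Conditions: iodine (1.0 equiv), NaHCO3, THF/H2O, 0 °C
Reagents that add atoms: iodine: [I][I]
Why: Electrophilic aromatic iodination under aqueous hydrogencarbonate should, as with resorcinol itself, enter the carbon between the two free hydroxyls, which keeps the molecule symmetric so that the two hydroxyls remain equivalent and no regiochemical choice arises later.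

Step 3
Reactants: 4 2-iodo-5-[(3-methylbut-2-en-1-yl)oxy]benzene-1,3-diol
Product: 8 3-(methoxymethoxy)-5-[(3-methylbut-2-en-1-yl)oxy]-2-(trimethylsilyl)phenol, via bis(trimethylsilyl) ether 5 (not isolated), via lithium phenolate 6 (not isolated), via aryl silyl ether 7 (not isolated)
Conditions: HMDS, THF, reflux, then evaporation; n-BuLi (1.05 equiv), THF, −78 → −40 °C; MOMCl, −78 °C → rt; aq. NH4Cl; MeOH, citric acid (cat.), rt
Reagents that add atoms: hexamethyldisilazane: C[Si](C)(C)N[Si](C)(C)C; chloromethyl methyl ether: COCCl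
Why: O-silylation, iodine–lithium exchange and retro-Brook rearrangement (1,3-shift of one silyl group from oxygen to the lithiated carbon) give one lithium phenolate whichever silyl ether migrates because 5 is symmetric, and O-alkylation with MOMCl followed by methanolysis of the remaining aryl silyl ether leaves a single phenol beside the C-silyl group.

Step 4
Reactants: 8 3-(methoxymethoxy)-5-[(3-methylbut-2-en-1-yl)oxy]-2-(trimethylsilyl)phenol
Product: 9 3-(methoxymethoxy)-5-[(3-methylbut-2-en-1-yl)oxy]-2-(trimethylsilyl)phenyl trifluoromethanesulfonate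
Conditions: Tf2O, pyridine, CH2Cl2, 0 °C
Reagents that add atoms: trifluoromethanesulfonic anhydride: O=S(=O)(OS(=O)(=O)C(F)(F)F)C(F)(F)F
Why: O-sulfonylation of an ortho-silyl phenol with Tf2O and pyridine is the standard last step towards ortho-silylaryl triflates and touches neither the MOM acetal nor the prenyl ether.

**Ring B fragment**

Step 5
Reactants: 10 2-bromo-4,5-dimethoxybenzaldehyde
Product: 11 2-bromo-4,5-dihydroxybenzaldehyde
Conditions: BBr3 (3 equiv), CH2Cl2, −78 °C → rt; H2O
Reagents that add atoms: none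
Why: Lewis-acid cleavage of aryl methyl ethers with BBr3 frees both phenols and leaves aldehyde and aryl bromide intact, the bromine being already fixed ortho to the formyl group and para to the C5 oxygen.

Step 6
Reactants: 11 2-bromo-4,5-dihydroxybenzaldehyde; 12 3-chloro-3-methylbut-1-yne
Product: 13 2-bromo-5-hydroxy-4-[(2-methylbut-3-yn-2-yl)oxy]benzaldehyde
Conditions: 12 (1.5 equiv), K2CO3 (1.1 equiv), KI (cat.), CuI (cat.), DMF, 60 °C, argon
Reagents that add atoms: none
Why: The hydroxyl para to the formyl group is the more acidic one, so one equivalent of carbonate forms its phenoxide selectively and copper-assisted Williamson-type substitution of the tertiary propargylic chloride should give the 4-O-ether.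

Step 7
Reactants: 13 2-bromo-5-hydroxy-4-[(2-methylbut-3-yn-2-yl)oxy]benzaldehyde
Product: 14 2-bromo-5-(methoxymethoxy)-4-[(2-methylbut-3-yn-2-yl)oxy]benzaldehyde
Conditions: MOMCl, i-Pr2NEt, CH2Cl2, 0 °C → rt
Reagents that add atoms: chloromethyl methyl ether: COCCl
Why: Williamson-type O-alkylation of the remaining phenol with MOMCl and a hindered amine base masks it as an acetal that survives heat, fluoride and organolithium reagents.

Step 8
Reactants: 14 2-bromo-5-(methoxymethoxy)-4-[(2-methylbut-3-yn-2-yl)oxy]benzaldehyde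
Product: 16 5-bromo-8-(methoxymethoxy)-2,2-dimethyl-2H-chromene-6-carbaldehyde, via allenylphenol 15 (not isolated)
Conditions: N,N-diethylaniline, 190 °C
Reagents that add atoms: none
Why: Aryl propargyl ether Claisen rearrangement to the only free ortho carbon, enolisation to allenylphenol 15, 1,5-hydrogen shift and 6π-electrocyclisation of the ortho-quinone methide should give the 2,2-dimethyl-2H-chromene.

Step 9
Reactants: 16 5-bromo-8-(methoxymethoxy)-2,2-dimethyl-2H-chromene-6-carbaldehyde; 17 tributyl(3-methylbut-2-en-1-yl)stannane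
Product: 18 8-(methoxymethoxy)-2,2-dimethyl-5-(3-methylbut-2-en-1-yl)-2H-chromene-6-carbaldehyde
Conditions: 17 (1.5 equiv), Pd(PPh3)4 (5 mol %), DMF, 100 °C
Reagents that add atoms: none
Why: Stille coupling of the aryl bromide, activated by the ortho formyl group, should end by reductive elimination at the unsubstituted terminus of the allylpalladium unit and so give the linear prenyl group, and the stannane does not add to the aldehyde.

Step 10
Reactants: 18 8-(methoxymethoxy)-2,2-dimethyl-5-(3-methylbut-2-en-1-yl)-2H-chromene-6-carbaldehyde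
Product: 19 6-ethynyl-8-(methoxymethoxy)-2,2-dimethyl-5-(3-methylbut-2-en-1-yl)-2H-chromene
Conditions: dimethyl (1-diazo-2-oxopropyl)phosphonate, K2CO3, MeOH, 0 °C → rt
Reagents that add atoms: dimethyl (1-diazo-2-oxopropyl)phosphonate: COP(=O)(OC)C(=[N+]=[N-])C(C)=O
Why: The Ohira–Bestmann variant of the Seyferth–Gilbert homologation turns the aldehyde into the terminal alkyne under mild carbonate/methanol conditions that the MOM ether and both alkenes tolerate.

Step 11
Reactants: 19 6-ethynyl-8-(methoxymethoxy)-2,2-dimethyl-5-(3-methylbut-2-en-1-yl)-2H-chromene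
Product: 21 3-[8-(methoxymethoxy)-2,2-dimethyl-5-(3-methylbut-2-en-1-yl)-2H-chromen-6-yl]prop-2-ynoic acid, via lithium acetylide 20 (not isolated)
Conditions: n-BuLi (1.05 equiv), THF, −78 °C; CO2, −78 → 0 °C; 1 M HCl to pH 3, 0 °C
Reagents that add atoms: carbon dioxide: O=C=O
Why: Deprotonation of the terminal alkyne and carboxylation of the lithium acetylide is the standard route to arylpropiolic acids, and brief cold acidification spares the MOM ether.

**Key step**

Step 12
Reactants: 9 3-(methoxymethoxy)-5-[(3-methylbut-2-en-1-yl)oxy]-2-(trimethylsilyl)phenyl trifluoromethanesulfonate; 21 3-[8-(methoxymethoxy)-2,2-dimethyl-5-(3-methylbut-2-en-1-yl)-2H-chromen-6-yl]prop-2-ynoic acid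
Product: 24 5-(methoxymethoxy)-2-[8-(methoxymethoxy)-2,2-dimethyl-5-(3-methylbut-2-en-1-yl)-2H-chromen-6-yl]-7-[(3-methylbut-2-en-1-yl)oxy]-4H-chromen-4-one, via aryne 22 (not isolated), via hydroxyaryl ynone 23 (not isolated)
Conditions: 9 (1.5 equiv), 21 (1 equiv), CsF (4 equiv), THF, 125 °C, sealed tube
Reagents that add atoms: none
Why: Fluoride removes the silyl group of 9 and expels triflate to give aryne 22, whose C5 OMOM group withdraws inductively and distorts the triple bond so that the cesium carboxylate of 21 adds at C8a, the carbon remote from that oxygen, leaving the aryl anion on C4a. The anion attacks the neighbouring ester carbonyl through a four-membered alkoxide that opens to the ortho-acyl phenoxide of 23, a formal insertion of the aryne into the C–O bond of the acid; this is the known behaviour of carboxylic acids towards arynes at elevated temperature, and with arylpropiolic acids it is known to continue to flavones. Ring C then closes by 6-endo-dig oxa-Michael addition of the C8a phenoxide to the ynone, and the proton of the acid ends on C3. No stereocentre is formed. The step needs oxygen at C8a with the carbonyl carbon at C4a, which the polarisation of the 3-alkoxyaryne secures, and 6-endo rather than 5-exo closure, which conjugate addition under basic, metal-free conditions favours. Prenyl ether, chromene and MOM acetals are inert to fluoride, and the carboxylate should outrun ene reactions of the alkenes with the aryne.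

**Endgame**

Step 13
Reactants: 24 5-(methoxymethoxy)-2-[8-(methoxymethoxy)-2,2-dimethyl-5-(3-methylbut-2-en-1-yl)-2H-chromen-6-yl]-7-[(3-methylbut-2-en-1-yl)oxy]-4H-chromen-4-one
Product: 25 7-hydroxy-5-(methoxymethoxy)-2-[8-(methoxymethoxy)-2,2-dimethyl-5-(3-methylbut-2-en-1-yl)-2H-chromen-6-yl]-8-(2-methylbut-3-en-2-yl)-4H-chromen-4-one
Conditions: Eu(fod)3 (10 mol %), CHCl3, 60 °C
Reagents that add atoms: none
Why: The Lewis-acid-promoted aromatic Claisen rearrangement ([3,3] shift) of the aryl prenyl ether delivers the allyl unit with inversion, as a 1,1-dimethylallyl group, to C8, the ortho carbon joined to C7 by the bond of higher double-bond character in the benzopyranone and the one not flanked by the C5 OMOM group.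

Step 14
Reactants: 25 7-hydroxy-5-(methoxymethoxy)-2-[8-(methoxymethoxy)-2,2-dimethyl-5-(3-methylbut-2-en-1-yl)-2H-chromen-6-yl]-8-(2-methylbut-3-en-2-yl)-4H-chromen-4-one
Product: 26 5,7-bis(methoxymethoxy)-2-[8-(methoxymethoxy)-2,2-dimethyl-5-(3-methylbut-2-en-1-yl)-2H-chromen-6-yl]-8-(2-methylbut-3-en-2-yl)-4H-chromen-4-one
Conditions: MOMCl, i-Pr2NEt, CH2Cl2, 0 °C → rt
Reagents that add atoms: chloromethyl methyl ether: COCCl
Why: Williamson-type O-alkylation of the acidic 7-hydroxyl removes the only acidic proton before the lithiation.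

Step 15
Reactants: 26 5,7-bis(methoxymethoxy)-2-[8-(methoxymethoxy)-2,2-dimethyl-5-(3-methylbut-2-en-1-yl)-2H-chromen-6-yl]-8-(2-methylbut-3-en-2-yl)-4H-chromen-4-one
Product: 29 3-hydroxy-5,7-bis(methoxymethoxy)-2-[8-(methoxymethoxy)-2,2-dimethyl-5-(3-methylbut-2-en-1-yl)-2H-chromen-6-yl]-8-(2-methylbut-3-en-2-yl)-4H-chromen-4-one, via 3-lithioflavone 27 (not isolated), via flavonyl boronate 28 (not isolated)
Conditions: LiN(i-Pr)2 (LDA, 1.5 equiv), THF, −78 °C; B(OMe)3, −78 → 0 °C; AcOH, 30 % aq. H2O2, 0 °C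
Reagents that add atoms: hydrogen peroxide: OO
Why: Carbonyl-directed deprotonation of C3–H by LDA, borylation of the vinyllithium and oxidative carbon-to-oxygen migration with buffered peroxide is the established way from flavones to flavonols, the cold short lithiation being chosen so that removal of C3–H beside the coordinating carbonyl precedes that of the benzylic CH2 on ring B, and the cold peroxide should leave the alkenes alone.

Step 16
Reactants: 29 3-hydroxy-5,7-bis(methoxymethoxy)-2-[8-(methoxymethoxy)-2,2-dimethyl-5-(3-methylbut-2-en-1-yl)-2H-chromen-6-yl]-8-(2-methylbut-3-en-2-yl)-4H-chromen-4-one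
Product: 30 Broussoflavonol D (3,5,7-trihydroxy-2-[8-hydroxy-2,2-dimethyl-5-(3-methylbut-2-en-1-yl)-2H-chromen-6-yl]-8-(2-methylbut-3-en-2-yl)-4H-chromen-4-one)
Conditions: 3 M aq. HCl, MeOH, 40 °C
Reagents that add atoms: none
Why: Acid-catalysed acetal exchange with methanol removes the three MOM groups, and dilute acid at moderate temperature should spare the chromene, the prenyl group and the 1,1-dimethylallyl group beside the 7-hydroxyl.

**Compound list**

1 | phloroglucinol (benzene-1,3,5-triol) | Oc1cc(O)cc(O)c1 | starting material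
2 | 3-methylbut-2-en-1-ol (prenol) | CC(C)=CCO | starting material
3 | 5-[(3-methylbut-2-en-1-yl)oxy]benzene-1,3-diol | CC(C)=CCOc1cc(O)cc(O)c1 | intermediate
4 | 2-iodo-5-[(3-methylbut-2-en-1-yl)oxy]benzene-1,3-diol | CC(C)=CCOc1cc(O)c(I)c(O)c1 | intermediate
5 | 2-iodo-5-[(3-methylbut-2-en-1-yl)oxy]-1,3-bis(trimethylsilyloxy)benzene | CC(C)=CCOc1cc(O[Si](C)(C)C)c(I)c(O[Si](C)(C)C)c1 | intermediate
6 | lithium 5-[(3-methylbut-2-en-1-yl)oxy]-2-(trimethylsilyl)-3-(trimethylsilyloxy)phenolate | [Li+].CC(C)=CCOc1cc([O-])c([Si](C)(C)C)c(O[Si](C)(C)C)c1 | intermediate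
7 | [2-(methoxymethoxy)-4-[(3-methylbut-2-en-1-yl)oxy]-6-(trimethylsilyloxy)phenyl]trimethylsilane | CC(C)=CCOc1cc(OCOC)c([Si](C)(C)C)c(O[Si](C)(C)C)c1 | intermediate
8 | 3-(methoxymethoxy)-5-[(3-methylbut-2-en-1-yl)oxy]-2-(trimethylsilyl)phenol | CC(C)=CCOc1cc(OCOC)c([Si](C)(C)C)c(O)c1 | intermediate
9 | 3-(methoxymethoxy)-5-[(3-methylbut-2-en-1-yl)oxy]-2-(trimethylsilyl)phenyl trifluoromethanesulfonate | CC(C)=CCOc1cc(OCOC)c([Si](C)(C)C)c(OS(=O)(=O)C(F)(F)F)c1 | intermediate
10 | 2-bromo-4,5-dimethoxybenzaldehyde | COc1cc(Br)c(C=O)cc1OC | starting material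
11 | 2-bromo-4,5-dihydroxybenzaldehyde | Oc1cc(Br)c(C=O)cc1O | intermediate
12 | 3-chloro-3-methylbut-1-yne | C#CC(C)(C)Cl | starting material
13 | 2-bromo-5-hydroxy-4-[(2-methylbut-3-yn-2-yl)oxy]benzaldehyde | C#CC(C)(C)Oc1cc(Br)c(C=O)cc1O | intermediate
14 | 2-bromo-5-(methoxymethoxy)-4-[(2-methylbut-3-yn-2-yl)oxy]benzaldehyde | C#CC(C)(C)Oc1cc(Br)c(C=O)cc1OCOC | intermediate
15 | 2-bromo-4-hydroxy-5-(methoxymethoxy)-3-(3-methylbuta-1,2-dien-1-yl)benzaldehyde | CC(C)=C=Cc1c(Br)c(C=O)cc(OCOC)c1O | intermediate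
16 | 5-bromo-8-(methoxymethoxy)-2,2-dimethyl-2H-chromene-6-carbaldehyde | O=Cc1cc(OCOC)c2c(c1Br)C=CC(C)(C)O2 | intermediate
17 | tributyl(3-methylbut-2-en-1-yl)stannane | CCCC[Sn](CCCC)(CCCC)CC=C(C)C | starting material
18 | 8-(methoxymethoxy)-2,2-dimethyl-5-(3-methylbut-2-en-1-yl)-2H-chromene-6-carbaldehyde | O=Cc1cc(OCOC)c2c(c1CC=C(C)C)C=CC(C)(C)O2 | intermediate
19 | 6-ethynyl-8-(methoxymethoxy)-2,2-dimethyl-5-(3-methylbut-2-en-1-yl)-2H-chromene | C#Cc1cc(OCOC)c2c(c1CC=C(C)C)C=CC(C)(C)O2 | intermediate
20 | lithium acetylide of 19 | [Li]C#Cc1cc(OCOC)c2c(c1CC=C(C)C)C=CC(C)(C)O2 | intermediate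
21 | 3-[8-(methoxymethoxy)-2,2-dimethyl-5-(3-methylbut-2-en-1-yl)-2H-chromen-6-yl]prop-2-ynoic acid | OC(=O)C#Cc1cc(OCOC)c2c(c1CC=C(C)C)C=CC(C)(C)O2 | intermediate
22 | 3-(methoxymethoxy)-5-[(3-methylbut-2-en-1-yl)oxy]benzyne (1,2-didehydrobenzene) | COCOC1=CC(OCC=C(C)C)=CC#C1 | intermediate
23 | 1-{2-hydroxy-6-(methoxymethoxy)-4-[(3-methylbut-2-en-1-yl)oxy]phenyl}-3-[8-(methoxymethoxy)-2,2-dimethyl-5-(3-methylbut-2-en-1-yl)-2H-chromen-6-yl]prop-2-yn-1-one (formed as its cesium phenoxide) | CC(C)=CCOc1cc(O)c(C(=O)C#Cc2cc(OCOC)c3c(c2CC=C(C)C)C=CC(C)(C)O3)c(OCOC)c1 | intermediate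
24 | 5-(methoxymethoxy)-2-[8-(methoxymethoxy)-2,2-dimethyl-5-(3-methylbut-2-en-1-yl)-2H-chromen-6-yl]-7-[(3-methylbut-2-en-1-yl)oxy]-4H-chromen-4-one | CC(C)=CCOc1cc(OCOC)c2c(=O)cc(-c3cc(OCOC)c4c(c3CC=C(C)C)C=CC(C)(C)O4)oc2c1 | intermediate
25 | 7-hydroxy-5-(methoxymethoxy)-2-[8-(methoxymethoxy)-2,2-dimethyl-5-(3-methylbut-2-en-1-yl)-2H-chromen-6-yl]-8-(2-methylbut-3-en-2-yl)-4H-chromen-4-one | C=CC(C)(C)c1c(O)cc(OCOC)c2c(=O)cc(-c3cc(OCOC)c4c(c3CC=C(C)C)C=CC(C)(C)O4)oc12 | intermediate
26 | 5,7-bis(methoxymethoxy)-2-[8-(methoxymethoxy)-2,2-dimethyl-5-(3-methylbut-2-en-1-yl)-2H-chromen-6-yl]-8-(2-methylbut-3-en-2-yl)-4H-chromen-4-one | C=CC(C)(C)c1c(OCOC)cc(OCOC)c2c(=O)cc(-c3cc(OCOC)c4c(c3CC=C(C)C)C=CC(C)(C)O4)oc12 | intermediate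
27 | 3-lithio derivative of 26 | C=CC(C)(C)c1c(OCOC)cc(OCOC)c2c(=O)c([Li])c(-c3cc(OCOC)c4c(c3CC=C(C)C)C=CC(C)(C)O4)oc12 | intermediate
28 | dimethyl boronate at C3 of 26 | C=CC(C)(C)c1c(OCOC)cc(OCOC)c2c(=O)c(B(OC)OC)c(-c3cc(OCOC)c4c(c3CC=C(C)C)C=CC(C)(C)O4)oc12 | intermediate
29 | 3-hydroxy-5,7-bis(methoxymethoxy)-2-[8-(methoxymethoxy)-2,2-dimethyl-5-(3-methylbut-2-en-1-yl)-2H-chromen-6-yl]-8-(2-methylbut-3-en-2-yl)-4H-chromen-4-one | C=CC(C)(C)c1c(OCOC)cc(OCOC)c2c(=O)c(O)c(-c3cc(OCOC)c4c(c3CC=C(C)C)C=CC(C)(C)O4)oc12 | intermediate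
30 | Broussoflavonol D | C=CC(C)(C)c1c(O)cc(O)c2c(=O)c(O)c(-c3cc(O)c4c(c3CC=C(C)C)C=CC(C)(C)O4)oc12 | target

**Step count**

Total: 16 steps. Longest linear sequence: 12 steps (steps 5–11, 12, 13–16, from 2-bromo-4,5-dimethoxybenzaldehyde).

**Steps most likely to fail**

Step 12. The aryl anion may be protonated before the acyl group migrates, which stops the reaction at simple O-arylation of the acid. The propiolate may also decarboxylate at the temperature the acyl transfer needs, or the phenoxide may close 5-exo. The fallback builds the same ynone by carbonylation. It sets out from 4 and 19. Monoprotection of 4 with MOMCl and i-Pr2NEt, the two hydroxyls being equivalent, gives 2-iodo-3-(methoxymethoxy)-5-[(3-methylbut-2-en-1-yl)oxy]phenol F1. PdCl2(PPh3)2-catalysed carbonylative Sonogashira coupling of F1 with alkyne 19 under CO (1 atm) in Et2NH/THF forms ynone 23, which the amine cyclises 6-endo-dig. The route is rejoined at 24.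

Step 13. The allyl unit may also migrate to C6. The Lewis acid may instead strip the prenyl group, or let the freed 7-hydroxyl add to the new vinyl group. The fallback replaces Lewis-acid promotion by a purely thermal shift with capture of the phenol as it forms, which addresses the last two failure modes but not a shift to C6. It sets out from 24, which is heated in N,N-diethylaniline with Ac2O and NaOAc at about 180 °C. This gives 5-(methoxymethoxy)-2-[8-(methoxymethoxy)-2,2-dimethyl-5-(3-methylbut-2-en-1-yl)-2H-chromen-6-yl]-8-(2-methylbut-3-en-2-yl)-4-oxo-4H-chromen-7-yl acetate F2. Methanolysis with K2CO3 in MeOH returns to 25.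

Step 9. Oxidative addition and transmetalation at the doubly flanked bromide may be slow, and the prenyl unit may be delivered with allylic transposition. The fallback brings in the five carbons in two stages. It sets out from 16. Stille coupling with allyltributylstannane and Pd(PPh3)4, where no regiochemical question arises, gives 5-allyl-8-(methoxymethoxy)-2,2-dimethyl-2H-chromene-6-carbaldehyde F3. Cross-metathesis of F3 with excess 2-methylbut-2-ene, using the second-generation Grubbs catalyst (H2IMes)(PCy3)Cl2Ru=CHPh, converts allyl into prenyl and returns to 18. The chromene double bond, cis-disubstituted next to a quaternary carbon, should not take part.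

Further compounds
F1 | step 12 | 2-iodo-3-(methoxymethoxy)-5-[(3-methylbut-2-en-1-yl)oxy]phenol | CC(C)=CCOc1cc(O)c(I)c(OCOC)c1
F2 | step 13 | 5-(methoxymethoxy)-2-[8-(methoxymethoxy)-2,2-dimethyl-5-(3-methylbut-2-en-1-yl)-2H-chromen-6-yl]-8-(2-methylbut-3-en-2-yl)-4-oxo-4H-chromen-7-yl acetate | C=CC(C)(C)c1c(OC(C)=O)cc(OCOC)c2c(=O)cc(-c3cc(OCOC)c4c(c3CC=C(C)C)C=CC(C)(C)O4)oc12
F3 | step 9 | 5-allyl-8-(methoxymethoxy)-2,2-dimethyl-2H-chromene-6-carbaldehyde | O=Cc1cc(OCOC)c2c(c1CC=C)C=CC(C)(C)O2
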